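**Plan**

- Retrosynthesis: the two C–Br bonds are cut first (each from a carbinol by SN2 inversion), then the side-chain carbinol (from a chloromethyl ketone). Next comes the ring C=C between the ring CH beside the CMe2 carbon and the ring carbon carrying the two-carbon branch. Last are the CMe2–CH(O) bond and the CH2–CH(OAc) bond.
- Forward: 4-chlorobut-2-ynal is extended by two reagent-controlled allyl-type additions to a linear ynal that already holds all ten skeletal carbons and the acetate. The only ring is then closed by an alkyne–carbonyl metathesis, an isomerisation that forms the trisubstituted ring alkene and moves the aldehyde oxygen onto the branch carbon that later carries bromine.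
- Enabling feature: the ring CH= sits beside the quaternary CMe2 carbon, so as an aldehyde it cannot enolise. The other alkene carbon carries the CHBr–CH2Cl branch, so it can be the inner carbon of a chloromethyl alkyne whose outer carbon accepts the oxygen.
- Stereochemistry: the acetate carbon comes from Brown allylation. The ring CHBr carbon comes from Brown reverse prenylation followed by inversion. The side-chain CHBr carbon comes from Corey–Bakshi–Shibata reduction followed by inversion.

Key step: step 8

Remark: 4-chlorobut-2-yn-1-ol, both antipodes of the α-pinene-derived boranes and 3-methylbuta-1,2-diene are taken as purchasable; the labile aldehydes 2 and 7 are used without purification.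

**Step 1**
Reactants: 1 4-chlorobut-2-yn-1-ol
Product: 2 4-chlorobut-2-ynal
Conditions: Dess–Martin periodinane (1.1 equiv), CH2Cl2, 0 °C to rt; short silica plug, used as a cold solution
Reagents that add atoms: none
Why: Dess–Martin oxidation of a primary propargylic alcohol should stop at the ynal under non-basic conditions that leave the propargylic chloride untouched.

**Step 2**
Reactants: 2 4-chlorobut-2-ynal
Product: 4 (4R)-7-chlorohept-1-en-5-yn-4-ol, via borinate ester 3 (not isolated)
Conditions: (+)-B-methoxydiisopinocampheylborane [from (−)-α-pinene], allylMgBr, Et2O, 0 °C to rt; then 2, −78 °C; H2O2, pH 7 phosphate buffer, MeOH, 0 °C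
Reagents that add atoms: allylmagnesium bromide C=CC[Mg]Br, whose allyl group is delivered as B-allylbis(isopinocampheyl)borane C=CCB([C@H]1C[C@H]2C[C@@H]([C@@H]1C)C2(C)C)[C@H]1C[C@H]2C[C@@H]([C@@H]1C)C2(C)C formed in the flask
Why: Brown asymmetric allylboration through a closed chair transition state should add allyl to the Re face of the ynal and set the (R)-propargylic carbinol under reagent control.

**Step 3**
Reactants: 4 (4R)-7-chlorohept-1-en-5-yn-4-ol
Product: 5 (4R)-7-chlorohept-1-en-5-yn-4-yl acetate
Conditions: Ac2O, pyridine, DMAP (cat.), CH2Cl2, 0 °C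
Reagents that add atoms: acetic anhydride CC(=O)OC(C)=O
Why: DMAP-catalysed acylation installs the acetate of the target at once, so that no protecting-group exchange is needed at this oxygen later.

**Step 4**
Reactants: 5 (4R)-7-chlorohept-1-en-5-yn-4-yl acetate
Product: 7 (3R)-6-chloro-1-oxohex-4-yn-3-yl acetate, via secondary ozonide 6 (not isolated)
Conditions: O3 (1.0 equiv, indicator-controlled), CH2Cl2, −78 °C; PPh3 (1.05 equiv), −78 to 0 °C
Reagents that add atoms: ozone [O-][O+]=O
Why: ozonolysis should cleave the terminal alkene far faster than the electron-poor internal alkyne, and neutral reduction of the ozonide should release the β-acetoxy aldehyde without base-induced loss of acetic acid.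

**Step 5**
Reactants: 7 (3R)-6-chloro-1-oxohex-4-yn-3-yl acetate
Product: 9 (4R,6R)-9-chloro-4-hydroxy-3,3-dimethylnon-1-en-7-yn-6-yl acetate, via borinate ester 8 (not isolated)
Conditions: (−)-diisopinocampheylborane [from (+)-α-pinene], 3-methylbuta-1,2-diene, THF, −25 °C; then 7, −78 °C; H2O2, pH 7 phosphate buffer, MeOH, 0 °C
Reagents that add atoms: 3-methylbuta-1,2-diene CC(C)=C=C, delivered as B-(3-methylbut-2-en-1-yl)bis(isopinocampheyl)borane CC(C)=CCB([C@@H]1C[C@@H]2C[C@H]([C@H]1C)C2(C)C)[C@@H]1C[C@@H]2C[C@H]([C@H]1C)C2(C)C formed in the flask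
Why: Brown reverse prenylation should add the prenylborane through its γ-carbon in a chair transition state to the Si face, creating the CMe2 quaternary carbon with its vinyl group and the (R)-carbinol, anti to the acetate, under reagent control.

**Step 6**
Reactants: 9 (4R,6R)-9-chloro-4-hydroxy-3,3-dimethylnon-1-en-7-yn-6-yl acetate
Product: 10 (4R,6R)-4-[(tert-butyldimethylsilyl)oxy]-9-chloro-3,3-dimethylnon-1-en-7-yn-6-yl acetate
Conditions: TBSOTf, 2,6-lutidine, CH2Cl2, 0 °C to rt
Reagents that add atoms: tert-butyldimethylsilyl triflate CC(C)(C)[Si](C)(C)OS(=O)(=O)C(F)(F)F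
Why: silylation with the triflate covers the hindered neopentyl hydroxyl so that the later β-oxygenated aldehyde cannot undergo retro-aldol cleavage or acetal formation.

**Step 7**
Reactants: 10 (4R,6R)-4-[(tert-butyldimethylsilyl)oxy]-9-chloro-3,3-dimethylnon-1-en-7-yn-6-yl acetate
Product: 12 (3R,5R)-5-(acetyloxy)-3-[(tert-butyldimethylsilyl)oxy]-8-chloro-2,2-dimethyloct-6-ynal, via secondary ozonide 11 (not isolated)
Conditions: O3 (1.0 equiv), CH2Cl2, −78 °C; PPh3 (1.05 equiv), −78 °C to rt
Reagents that add atoms: ozone [O-][O+]=O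
Why: chemoselective ozonolysis of the monosubstituted alkene should unmask the aldehyde on the quaternary carbon, which has no α-hydrogen and so can neither enolise nor eliminate the β-silyloxy group.

**Step 8**
Reactants: 12 (3R,5R)-5-(acetyloxy)-3-[(tert-butyldimethylsilyl)oxy]-8-chloro-2,2-dimethyloct-6-ynal
Product: 14 (1R,5R)-5-[(tert-butyldimethylsilyl)oxy]-2-(2-chloroacetyl)-4,4-dimethylcyclohex-2-en-1-yl acetate, via fused 2H-oxete 13 (not isolated)
Conditions: BF3·OEt2 (30 mol %), CH2Cl2, 0 °C to rt
Reagents that add atoms: none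
Why: BF3 activates the non-enolisable aldehyde, the alkyne carbon next to the acetoxy carbinol attacks the carbonyl carbon, and the carbonyl oxygen captures the developing vinyl cation at the chloromethyl-bearing carbon to give the fused 2H-oxete 13, which opens by thermal 4π electrocyclic ring opening to the 1-acylcyclohexene 14. The closest known reaction type is the Lewis or Brønsted acid promoted intramolecular alkyne–carbonyl metathesis of ω-alkynals to 1-acylcycloalkenes, which includes dialkyl alkynes. The six-membered carbocycle closes in the 6-exo-dig mode, and the transient four-membered oxete closes by O–C bond formation onto the outer alkyne carbon (formal [2+2]). No permanent stereocentre is created: the oxete CH–O centre vanishes on ring opening, and the two existing carbinol centres are neither enolisable nor ionised under these conditions. The step needs exo rather than endo regiochemistry and retention of the propargylic acetate; the tether length and the gem-dimethyl (Thorpe–Ingold) effect favour the six- over the seven-membered closure, and the endo mode would place positive charge beside the acetoxy-bearing carbon. The absence of α-hydrogens on the aldehyde excludes aldol and ene pathways, and catalytic acid at low temperature should spare the silyl ether and the acetate.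

**Step 9**
Reactants: 14 (1R,5R)-5-[(tert-butyldimethylsilyl)oxy]-2-(2-chloroacetyl)-4,4-dimethylcyclohex-2-en-1-yl acetate
Product: 15 (1R,5R)-5-[(tert-butyldimethylsilyl)oxy]-2-[(1S)-2-chloro-1-hydroxyethyl]-4,4-dimethylcyclohex-2-en-1-yl acetate
Conditions: (S)-2-methyl-CBS-oxazaborolidine [(S)-1-methyl-3,3-diphenylhexahydropyrrolo[1,2-c][1,3,2]oxazaborole] (20 mol %), BH3·SMe2, THF, −20 °C; MeOH quench
Reagents that add atoms: none
Why: in this Corey–Bakshi–Shibata reduction the cyclohexenyl group acts as the large and CH2Cl as the small substituent, so the (S)-oxazaborolidine should deliver hydride 1,2 to give the (S)-chlorohydrin, as with aryl chloromethyl ketones.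

**Step 10**
Reactants: 15 (1R,5R)-5-[(tert-butyldimethylsilyl)oxy]-2-[(1S)-2-chloro-1-hydroxyethyl]-4,4-dimethylcyclohex-2-en-1-yl acetate
Product: 16 (1R,5R)-2-[(1S)-2-chloro-1-hydroxyethyl]-5-hydroxy-4,4-dimethylcyclohex-2-en-1-yl acetate
Conditions: HF·pyridine, THF/pyridine, 0 to 40 °C
Reagents that add atoms: none
Why: acidic fluoride should remove the hindered silyl ether without the basic conditions that would close the chlorohydrin to an epoxide or move the acetate.

**Step 11**
Reactants: 16 (1R,5R)-2-[(1S)-2-chloro-1-hydroxyethyl]-5-hydroxy-4,4-dimethylcyclohex-2-en-1-yl acetate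
Product: 17 (1R,5S)-5-bromo-2-[(1R)-1-bromo-2-chloroethyl]-4,4-dimethylcyclohex-2-en-1-yl acetate
Conditions: CBr4 (5 equiv), PPh3 (4.5 equiv, added last in portions), CH2Cl2, 0 to 40 °C
Reagents that add atoms: carbon tetrabromide BrC(Br)(Br)Br
Why: in this double Appel reaction bromide should displace each alkoxyphosphonium with inversion: the allylic one quickly (SN2' at the ring CH is blocked by the adjacent quaternary carbon) and the neopentyl one through the half-chair conformer with an axial leaving group and an open equatorial approach, as in the conversion of axial 3-hydroxy-4,4-dimethylcyclohexanes into equatorial bromides, which sets (1R) in the side chain and (5S) in the ring.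

**Compound list**

1 | 4-chlorobut-2-yn-1-ol | OCC#CCCl | starting material
2 | 4-chlorobut-2-ynal | O=CC#CCCl | intermediate
3 | (4R)-7-chlorohept-1-en-5-yn-4-yl bis(isopinocampheyl)borinate | C=CC[C@@H](OB([C@H]1C[C@H]2C[C@@H]([C@@H]1C)C2(C)C)[C@H]1C[C@H]2C[C@@H]([C@@H]1C)C2(C)C)C#CCCl | intermediate (not isolated)
4 | (4R)-7-chlorohept-1-en-5-yn-4-ol | C=CC[C@@H](O)C#CCCl | intermediate
5 | (4R)-7-chlorohept-1-en-5-yn-4-yl acetate | C=CC[C@@H](OC(C)=O)C#CCCl | intermediate
6 | (2R)-5-chloro-1-(1,2,4-trioxolan-3-yl)pent-3-yn-2-yl acetate (secondary ozonide of 5) | C1(OCOO1)C[C@@H](OC(C)=O)C#CCCl | intermediate (not isolated)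
7 | (3R)-6-chloro-1-oxohex-4-yn-3-yl acetate | O=CC[C@@H](OC(C)=O)C#CCCl | intermediate
8 | (4R,6R)-6-(acetyloxy)-9-chloro-3,3-dimethylnon-1-en-7-yn-4-yl bis(isopinocampheyl)borinate | C=CC(C)(C)[C@H](OB([C@@H]1C[C@@H]2C[C@H]([C@H]1C)C2(C)C)[C@@H]1C[C@@H]2C[C@H]([C@H]1C)C2(C)C)C[C@@H](OC(C)=O)C#CCCl | intermediate (not isolated)
9 | (4R,6R)-9-chloro-4-hydroxy-3,3-dimethylnon-1-en-7-yn-6-yl acetate | C=CC(C)(C)[C@H](O)C[C@@H](OC(C)=O)C#CCCl | intermediate
10 | (4R,6R)-4-[(tert-butyldimethylsilyl)oxy]-9-chloro-3,3-dimethylnon-1-en-7-yn-6-yl acetate | C=CC(C)(C)[C@H](O[Si](C)(C)C(C)(C)C)C[C@@H](OC(C)=O)C#CCCl | intermediate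
11 | (3R,5R)-3-[(tert-butyldimethylsilyl)oxy]-8-chloro-2-methyl-2-(1,2,4-trioxolan-3-yl)oct-6-yn-5-yl acetate (secondary ozonide of 10) | C1(OCOO1)C(C)(C)[C@H](O[Si](C)(C)C(C)(C)C)C[C@@H](OC(C)=O)C#CCCl | intermediate (not isolated)
12 | (3R,5R)-5-(acetyloxy)-3-[(tert-butyldimethylsilyl)oxy]-8-chloro-2,2-dimethyloct-6-ynal | O=CC(C)(C)[C@H](O[Si](C)(C)C(C)(C)C)C[C@@H](OC(C)=O)C#CCCl | intermediate
13 | (2R,4R)-4-[(tert-butyldimethylsilyl)oxy]-8-(chloromethyl)-5,5-dimethyl-7-oxabicyclo[4.2.0]oct-1(8)-en-2-yl acetate | CC(=O)O[C@@H]1C[C@@H](O[Si](C)(C)C(C)(C)C)C(C)(C)C2OC(CCl)=C12 | intermediate (not isolated)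
14 | (1R,5R)-5-[(tert-butyldimethylsilyl)oxy]-2-(2-chloroacetyl)-4,4-dimethylcyclohex-2-en-1-yl acetate | CC(=O)O[C@@H]1C[C@@H](O[Si](C)(C)C(C)(C)C)C(C)(C)C=C1C(=O)CCl | intermediate
15 | (1R,5R)-5-[(tert-butyldimethylsilyl)oxy]-2-[(1S)-2-chloro-1-hydroxyethyl]-4,4-dimethylcyclohex-2-en-1-yl acetate | CC(=O)O[C@@H]1C[C@@H](O[Si](C)(C)C(C)(C)C)C(C)(C)C=C1[C@H](O)CCl | intermediate
16 | (1R,5R)-2-[(1S)-2-chloro-1-hydroxyethyl]-5-hydroxy-4,4-dimethylcyclohex-2-en-1-yl acetate | CC(=O)O[C@@H]1C[C@@H](O)C(C)(C)C=C1[C@H](O)CCl | intermediate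
17 | (1R,5S)-5-bromo-2-[(1R)-1-bromo-2-chloroethyl]-4,4-dimethylcyclohex-2-en-1-yl acetate | CC(=O)O[C@@H]1C[C@H](Br)C(C)(C)C=C1[C@@H](Br)CCl | target

Total step count: 11. Longest linear sequence: 11 steps (the route is fully linear from 1).

**Steps most likely to fail**

Step 8. The alkyne carries an electron-withdrawing group on each propargylic carbon and may be too weak a π-nucleophile, so that acid-induced ionisation or migration of the propargylic acetate, or loss of the silyl ether, overtakes cyclisation. The fallback sets out from enyne 10 and comes back at enone 14. Ring-closing enyne metathesis (second-generation Grubbs catalyst RuCl2(=CHPh)(H2IMes)(PCy3), toluene, 80 °C) should close the same ring bond and give the cross-conjugated diene (1R,5R)-5-[(tert-butyldimethylsilyl)oxy]-2-(3-chloroprop-1-en-2-yl)-4,4-dimethylcyclohex-2-en-1-yl acetate F1. Dihydroxylation of its less hindered 1,1-disubstituted alkene (OsO4 cat., N-methylmorpholine N-oxide) should give (1R,5R)-5-[(tert-butyldimethylsilyl)oxy]-2-(1-chloro-2,3-dihydroxypropan-2-yl)-4,4-dimethylcyclohex-2-en-1-yl acetate F2, and glycol cleavage with NaIO4 should then give 14.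

Step 11. Displacement at the neopentyl ring carbinol is slow, and during that time the allylic bromide formed first may epimerise by bromide exchange, eliminate, or be taken up by free phosphine; the axial oxyphosphonium may also eliminate towards the ring CH2 or be intercepted by the acetate. The fallback sets out from diol 16 and comes back at 17, with the allylic bromide made last. Selective silylation of the unhindered allylic hydroxyl (Et3SiCl, imidazole, CH2Cl2, −20 °C) should give (1R,5R)-2-[(1S)-2-chloro-1-[(triethylsilyl)oxy]ethyl]-5-hydroxy-4,4-dimethylcyclohex-2-en-1-yl acetate F3. The neopentyl carbinol alone is then brominated with inversion (CBr4, PPh3, prolonged) to (1R,5S)-5-bromo-2-[(1S)-2-chloro-1-[(triethylsilyl)oxy]ethyl]-4,4-dimethylcyclohex-2-en-1-yl acetate F4. HF·pyridine should free (1R,5S)-5-bromo-2-[(1S)-2-chloro-1-hydroxyethyl]-4,4-dimethylcyclohex-2-en-1-yl acetate F5, and a short Appel reaction at 0 °C should give 17.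

Step 5. The β-acetoxy aldehyde 7 may lose acetic acid by E1cB elimination to a conjugated enynal before or during prenylboration, and reagent control may be eroded by the existing centre. The fallback sets out from alcohol 4 and comes back at 9, with the acetate introduced only after the second carbinol exists. Ozonolysis of the free homoallylic alcohol (O3, then PPh3) should give (3R)-6-chloro-3-hydroxyhex-4-ynal F6, whose hydroxyl is a far poorer leaving group. The same prenylborane as in step 5 should give the anti diol (4R,6R)-9-chloro-3,3-dimethylnon-1-en-7-yne-4,6-diol F7. Site-selective acetylation of the unhindered propargylic hydroxyl over the neopentyl one (Ac2O, 2,4,6-collidine, −20 °C) should give 9.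

**Further compounds**

F1 | step 8 | (1R,5R)-5-[(tert-butyldimethylsilyl)oxy]-2-(3-chloroprop-1-en-2-yl)-4,4-dimethylcyclohex-2-en-1-yl acetate | CC(=O)O[C@@H]1C[C@@H](O[Si](C)(C)C(C)(C)C)C(C)(C)C=C1C(=C)CCl
F2 | step 8 | (1R,5R)-5-[(tert-butyldimethylsilyl)oxy]-2-(1-chloro-2,3-dihydroxypropan-2-yl)-4,4-dimethylcyclohex-2-en-1-yl acetate | CC(=O)O[C@@H]1C[C@@H](O[Si](C)(C)C(C)(C)C)C(C)(C)C=C1C(O)(CO)CCl
F3 | step 11 | (1R,5R)-2-[(1S)-2-chloro-1-[(triethylsilyl)oxy]ethyl]-5-hydroxy-4,4-dimethylcyclohex-2-en-1-yl acetate | CC(=O)O[C@@H]1C[C@@H](O)C(C)(C)C=C1[C@H](O[Si](CC)(CC)CC)CCl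
F4 | step 11 | (1R,5S)-5-bromo-2-[(1S)-2-chloro-1-[(triethylsilyl)oxy]ethyl]-4,4-dimethylcyclohex-2-en-1-yl acetate | CC(=O)O[C@@H]1C[C@H](Br)C(C)(C)C=C1[C@H](O[Si](CC)(CC)CC)CCl
F5 | step 11 | (1R,5S)-5-bromo-2-[(1S)-2-chloro-1-hydroxyethyl]-4,4-dimethylcyclohex-2-en-1-yl acetate | CC(=O)O[C@@H]1C[C@H](Br)C(C)(C)C=C1[C@H](O)CCl
F6 | step 5 | (3R)-6-chloro-3-hydroxyhex-4-ynal | O=CC[C@@H](O)C#CCCl
F7 | step 5 | (4R,6R)-9-chloro-3,3-dimethylnon-1-en-7-yne-4,6-diol | C=CC(C)(C)[C@H](O)C[C@@H](O)C#CCCl
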